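**Assumption:** plakortolide numbering is used throughout (C1 = lactone C=O, C3 and C6 = peroxide carbons, C4 = lactone carbinol carbon); the target is (3R,4R,6S,13E,15E).

## Retrosynthetic overview

1. C13=C14 is cut by Horner–Wadsworth–Emmons olefination, giving a saturated C13 aldehyde and diethyl cinnamylphosphonate.
2. The C7–C12 chain is cut at C8–C9 (cross-metathesis, then diimide), giving a C6-allyl peroxylactone and hex-5-enal.
3. The C6–C7 bond is cut (allylsilane plus cyclic peroxycarbenium ion, sets C6), giving a bicyclic 6-methoxy peroxy-ketal lactone.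
4. Both rings are opened together: the 1,2-dioxane first (peroxy-Michael, sets C3), then the γ-lactone, in the same flask; the O–O unit comes from ozone via Criegee/methanol trapping of an acyclic hydroxy dienoate.
5. The dienoate comes from (S)-2-methylglycidol (Sharpless epoxidation of methallyl alcohol sets C4), isopropenyl Grignard and a Wittig ylide.

## Route

**Step 1**
Reactants: 1 2-methylprop-2-en-1-ol
Product: 2 (2S)-(2-methyloxiran-2-yl)methanol [(S)-2-methylglycidol]
Conditions: Ti(OiPr)4 (5 mol %), L-(+)-DIPT (7 mol %), t-BuOOH, 4 Å MS, CH2Cl2, −20 °C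
Reagents that add atoms: tert-butyl hydroperoxide, CC(C)(C)OO
Why: Sharpless asymmetric epoxidation; the L-(+)-tartrate catalyst delivers oxygen to the face that gives the (S)-epoxide (about 93–95% ee expected), and this quaternary carbon becomes C4.

**Step 2**
Reactants: 2 (S)-2-methylglycidol; 3 isopropenylmagnesium bromide
Product: 4 (2R)-2,4-dimethylpent-4-ene-1,2-diol
Conditions: 3 (3 equiv), CuI (10 mol %), THF, −30 → 0 °C
Reagents that add atoms: none
Why: Copper-catalysed Grignard opening (SN2) at the CH2 terminus of the 2,2-disubstituted epoxide leaves the quaternary carbinol untouched (the label changes S → R only through CIP priorities), and the degenerate Payne rearrangement of the alkoxide returns the same enantiomer.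

**Step 3**
Reactants: 4 (2R)-2,4-dimethylpent-4-ene-1,2-diol; 5 ethyl (triphenylphosphoranylidene)acetate
Product: 7 ethyl (2E,4R)-4-hydroxy-4,6-dimethylhepta-2,6-dienoate, via hydroxy aldehyde 6 (not isolated)
Conditions: IBX (1.5 equiv), 5 (1.5 equiv), DMSO, 23 °C
Reagents that add atoms: none
Why: Tandem IBX oxidation–Wittig olefination; IBX oxidises the primary alcohol of the 1,2-diol without glycol cleavage and the stabilised ylide traps the α-hydroxy aldehyde E-selectively, with C4 not involved.

**Step 4**
Reactants: 7 ethyl (2E,4R)-4-hydroxy-4,6-dimethylhepta-2,6-dienoate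
Product: 10 (3R,4R,6RS)-3,6-epidioxy-6-methoxy-4-methylheptan-4-olide [cis-fused 1,2-dioxane/γ-lactone; C6 epimers], via hydroperoxy ketal 8 (not isolated), via dioxane hydroxy ester 9 (not isolated)
Conditions: O3, CH2Cl2/MeOH 4:1, −78 °C; N2 purge, evaporate; Et2NH (0.5 equiv), CF3CH2OH, 0 → 23 °C; PPTS (cat.), CH2Cl2, 23 °C
Reagents that add atoms: ozone, [O-][O+]=O; methanol, CO
Why: Ozone attacks only the electron-rich 1,1-disubstituted alkene and methanol traps the Criegee carbonyl oxide as the α-methoxy hydroperoxide 8, whose amine-promoted 6-exo peroxy-Michael (oxa-Michael) addition through a chair with the enoate and C4–Me equatorial and C4–OH axial gives the 3,4-cis dioxane 9, which lactonises directly, so C3 (R) is set from C4 while the C6 ketal epimers do not matter because C6 is ionised in step 5.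

**Step 5**
Reactants: 10 bicyclic methoxy peroxy-ketal lactone; 11 allyltrimethylsilane
Product: 13 (3R,4R,6S)-3,6-epidioxy-4,6-dimethylnon-8-en-4-olide, via peroxycarbenium triflate 12 (not isolated)
Conditions: 11 (3 equiv), TMSOTf (0.5 equiv), CH2Cl2, −78 → −40 °C
Reagents that add atoms: none
Why: Hosomi–Sakurai allylation of the cyclic peroxycarbenium ion formed by Lewis-acid ionisation of the monoperoxy ketal; the allylsilane is expected to add axially to the half-chair that keeps C4–Me and the C3 side chain pseudo-equatorial and the C4 lactone oxygen pseudo-axial, placing allyl cis to the lactone oxygen and C6–Me cis to C4–Me (6S).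

**Step 6**
Reactants: 14 hex-5-en-1-ol
Product: 15 hex-5-enal
Conditions: TEMPO (10 mol %), PhI(OAc)2 (1.1 equiv), CH2Cl2, 23 °C
Reagents that add atoms: none
Why: TEMPO/oxoammonium oxidation of a primary alcohol stops at the aldehyde and leaves the terminal alkene alone; no stereocentre is involved.

**Step 7**
Reactants: 13 allyl peroxylactone; 15 hex-5-enal
Product: 16 (3R,4R,6S,8E)-3,6-epidioxy-4,6-dimethyl-13-oxotridec-8-en-4-olide (E/Z mixture, E drawn)
Conditions: Grubbs II (5 mol %), 15 (3 equiv), CH2Cl2, 40 °C
Reagents that add atoms: none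
Why: Olefin cross-metathesis of two unhindered terminal alkenes driven by excess 15 and loss of ethylene; the dialkyl peroxide, lactone and aldehyde should be inert to the Ru carbene, and the E/Z ratio is irrelevant because this alkene is reduced next.

**Step 8**
Reactants: 16 enal peroxylactone
Product: 17 (3R,4R,6S)-3,6-epidioxy-4,6-dimethyl-13-oxotridecan-4-olide
Conditions: KO2CN=NCO2K (10 equiv), AcOH (20 equiv), CH2Cl2, 0 → 23 °C
Reagents that add atoms: none
Why: Diimide reduction (concerted syn transfer of H2) saturates the isolated C=C but not the O–O bond, lactone or aldehyde, and the acid-generated reagent has no hydrazide to condense with the aldehyde.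

**Step 9**
Reactants: 17 saturated aldehyde; 18 diethyl [(2E)-3-phenylprop-2-en-1-yl]phosphonate
Product: 19 plakortolide Q
Conditions: 18 (1.3 equiv), LiHMDS (1.2 equiv), THF, −78 °C; then 17, −78 → 0 °C
Reagents that add atoms: none
Why: Horner–Wadsworth–Emmons olefination with an allylic phosphonate forms the 13E alkene while the 15E alkene comes intact from the reagent; the base is fully consumed by excess phosphonate before the peroxylactone is added, so C3, C4 and C6 are untouched.

## Compound list

1 | 2-methylprop-2-en-1-ol | C=C(C)CO | starting material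
2 | (2S)-(2-methyloxiran-2-yl)methanol | OC[C@@]1(C)CO1 | intermediate
3 | isopropenylmagnesium bromide | CC(=C)[Mg]Br | starting material
4 | (2R)-2,4-dimethylpent-4-ene-1,2-diol | C=C(C)C[C@@](C)(O)CO | intermediate
5 | ethyl (triphenylphosphoranylidene)acetate | CCOC(=O)C=P(c1ccccc1)(c1ccccc1)c1ccccc1 | starting material
6 | (2R)-2-hydroxy-2,4-dimethylpent-4-enal | C=C(C)C[C@@](C)(O)C=O | intermediate
7 | ethyl (2E,4R)-4-hydroxy-4,6-dimethylhepta-2,6-dienoate | C=C(C)C[C@@](C)(O)/C=C/C(=O)OCC | intermediate
8 | ethyl (2E,4R)-6-hydroperoxy-4-hydroxy-6-methoxy-4-methylhept-2-enoate (C6 epimers) | COC(C)(OO)C[C@@](C)(O)/C=C/C(=O)OCC | intermediate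
9 | ethyl [(3R,4R)-4-hydroxy-6-methoxy-4,6-dimethyl-1,2-dioxan-3-yl]acetate (C6 epimers) | COC1(C)C[C@@](C)(O)[C@@H](CC(=O)OCC)OO1 | intermediate
10 | (3R,4R,6RS)-3,6-epidioxy-6-methoxy-4-methylheptan-4-olide | COC1(C)C[C@@]2(C)OC(=O)C[C@H]2OO1 | intermediate
11 | allyltrimethylsilane | C=CC[Si](C)(C)C | starting material
12 | cyclic C6 peroxycarbenium ion of 10, triflate salt | CC1=[O+]O[C@@H]2CC(=O)O[C@]2(C)C1.[O-]S(=O)(=O)C(F)(F)F | intermediate
13 | (3R,4R,6S)-3,6-epidioxy-4,6-dimethylnon-8-en-4-olide | C[C@]1(CC=C)C[C@@]2(C)OC(=O)C[C@H]2OO1 | intermediate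
14 | hex-5-en-1-ol | C=CCCCCO | starting material
15 | hex-5-enal | C=CCCCC=O | intermediate
16 | (3R,4R,6S,8E)-3,6-epidioxy-4,6-dimethyl-13-oxotridec-8-en-4-olide | C[C@]1(C/C=C/CCCC=O)C[C@@]2(C)OC(=O)C[C@H]2OO1 | intermediate
17 | (3R,4R,6S)-3,6-epidioxy-4,6-dimethyl-13-oxotridecan-4-olide | C[C@]1(CCCCCCC=O)C[C@@]2(C)OC(=O)C[C@H]2OO1 | intermediate
18 | diethyl [(2E)-3-phenylprop-2-en-1-yl]phosphonate | CCOP(=O)(C/C=C/c1ccccc1)OCC | starting material
19 | plakortolide Q, (3R,4R,6S,13E,15E)-3,6-epidioxy-4,6-dimethyl-16-phenylhexadeca-13,15-dien-4-olide | C[C@]1(CCCCCC/C=C/C=C/c2ccccc2)C[C@@]2(C)OC(=O)C[C@H]2OO1 | target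

## Step count and risks

Total steps: 9. Longest linear sequence: 8 (1 → 2 → 4 → 7 → 10 → 13 → 16 → 17 → 19); step 6 is a one-step side branch. No protecting groups are used.

The three steps most likely to fail:

**Step 4 (ozonolysis / Criegee trapping / peroxy-Michael / lactonisation).** The risks are the wrong fragmentation of the primary ozonide (methyl ketone instead of the methoxy hydroperoxide), epoxidation instead of Michael addition, or slow lactonisation. The fallback sets out from 7 and returns at 10. It takes the peroxide oxygens from hydrogen peroxide instead of ozone: ozonolysis of 7 in CH2Cl2 with Me2S work-up gives the isolated methyl ketone ethyl (2E,4R)-4-hydroxy-4-methyl-6-oxohept-2-enoate F1. Perhydrolysis of F1 with urea–H2O2 and catalytic Sc(OTf)3 in MeOH gives the hydroperoxy ketal 8, which is cyclised with Et2NH in CF3CH2OH through 9 to 10 as before.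

**Step 5 (allylation of the bicyclic peroxy ketal).** The risks are ionisation of the ring C–O bond instead of the methoxy group, fragmentation of the cation, or low facial selectivity at C6. The fallback sets out from 8 and returns at 13. It forms the C6–C7 bond before any ring exists and gives up control at C6: Lewis-acid allylation (TiCl4, 11, CH2Cl2, −78 °C) of the acyclic hydroperoxy ketal 8 gives the tertiary hydroperoxide ethyl (2E,4R,6RS)-6-hydroperoxy-4-hydroxy-4,6-dimethylnona-2,8-dienoate F2. Et2NH in CF3CH2OH then closes the dioxane to ethyl [(3R,4R,6RS)-4-hydroxy-4,6-dimethyl-6-(prop-2-en-1-yl)-1,2-dioxan-3-yl]acetate F3 and the lactone, giving 13 together with its C6 epimer (3R,4R,6R)-3,6-epidioxy-4,6-dimethylnon-8-en-4-olide F4, which is removed by chromatography.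

**Step 9 (olefination next to a base-sensitive β-peroxy lactone).** The risks are retro-Michael opening by the phosphonate anion and incomplete 13E selectivity. The fallback sets out from 17 and returns at 19. It uses a geometry-unselective olefination under weak base followed by thermodynamic isomerisation: Wittig reaction of 17 with cinnamyltriphenylphosphonium chloride, K2CO3 and 18-crown-6 in CH2Cl2 gives a 13Z/13E mixture whose new component is (3R,4R,6S,13Z,15E)-3,6-epidioxy-4,6-dimethyl-16-phenylhexadeca-13,15-dien-4-olide F5. Catalytic I2 in CH2Cl2 under daylight converts the mixture into the (13E,15E) diene 19.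

## Further compounds

F1 | step 4 | ethyl (2E,4R)-4-hydroxy-4-methyl-6-oxohept-2-enoate | CC(=O)C[C@@](C)(O)/C=C/C(=O)OCC
F2 | step 5 | ethyl (2E,4R,6RS)-6-hydroperoxy-4-hydroxy-4,6-dimethylnona-2,8-dienoate | C=CCC(C)(OO)C[C@@](C)(O)/C=C/C(=O)OCC
F3 | step 5 | ethyl [(3R,4R,6RS)-4-hydroxy-4,6-dimethyl-6-(prop-2-en-1-yl)-1,2-dioxan-3-yl]acetate | C=CCC1(C)C[C@@](C)(O)[C@@H](CC(=O)OCC)OO1
F4 | step 5 | (3R,4R,6R)-3,6-epidioxy-4,6-dimethylnon-8-en-4-olide | C[C@@]1(CC=C)C[C@@]2(C)OC(=O)C[C@H]2OO1
F5 | step 9 | (3R,4R,6S,13Z,15E)-3,6-epidioxy-4,6-dimethyl-16-phenylhexadeca-13,15-dien-4-olide | C[C@]1(CCCCCC/C=C\C=C\c2ccccc2)C[C@@]2(C)OC(=O)C[C@H]2OO1
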